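Everything rests on opening ring A at C1–C2 (eudesmane numbering). Two features make this safe: C3 is oxygenated and flanked by the fully substituted C4, and C1 sits on the quaternary C10, so a C3 methyl ketone enolises only towards C2 and a C1 aldehyde not at all. An amine-salt aldol condensation then closes ring A in one operation as the cis-fused Δ1-3-ketone. The precursor is a ring B cyclohexane (a 1,2-seco-eudesmane) with cis-disposed C5 and C10 arms, the C4 tertiary acetate of the target already in place, the C7 isopropyl group and a C8 dioxolane; it is assembled from (R)-cryptone, an (R)-lactaldehyde ether and a one-carbon alkoxymethyl unit.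

Key step: step 17

Remark: the C4 carbinol centre of 11–23 and the C10 carbinol centre of 18 are erased later; they are drawn as the expected major epimers, and any minor epimer converges at 24 and 19.

Step 1
Reactants: 1 3-methylbutanal; 2 but-3-en-2-one
Product: 3 (2R)-5-oxo-2-(propan-2-yl)hexanal
Conditions: (R)-2-[methoxy(diphenyl)methyl]pyrrolidine (5 mol%), ethyl 3,4-dihydroxybenzoate (20 mol%), neat, 4 °C
Reagents that add atoms: none
Why: Enamine-catalysed asymmetric Michael addition; the diarylmethyl ether group of the (R)-catalyst shields one face of the E-enamine of 1, so the enone should add to the open Re face and set the future C7 as R.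

Step 2
Reactants: 3 (2R)-5-oxo-2-(propan-2-yl)hexanal
Product: 5 (4R)-4-(propan-2-yl)cyclohex-2-en-1-one [(R)-cryptone], via aldol adduct 4 (not isolated)
Conditions: LiOH, iPrOH, 23 °C
Reagents that add atoms: none
Why: Intramolecular aldol condensation (methyl ketone enolate onto the aldehyde, then E1cB dehydration) gives the conjugated cyclohexenone; mild hydroxide at ambient temperature should cyclise faster than it epimerises the α-branched aldehyde.

Step 3
Reactants: 6 methyl (2R)-2-hydroxypropanoate
Product: 7 methyl (2R)-2-(benzyloxy)propanoate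
Conditions: benzyl 2,2,2-trichloroacetimidate, TfOH (cat.), cyclohexane/CH2Cl2, 23 °C
Reagents that add atoms: benzyl 2,2,2-trichloroacetimidate, N=C(OCc1ccccc1)C(Cl)(Cl)Cl
Why: Acid-catalysed O-benzylation with the trichloroacetimidate avoids base, so the lactate stereocentre should not racemise.

Step 4
Reactants: 7 methyl (2R)-2-(benzyloxy)propanoate
Product: 9 (2R)-2-(benzyloxy)propanal, via aluminium hemiacetal 8 (not isolated)
Conditions: iBu2AlH, CH2Cl2, −78 °C
Reagents that add atoms: none
Why: Partial hydride reduction of an α-alkoxy ester; the chelated tetrahedral aluminium hemiacetal persists at −78 °C and releases the aldehyde only on aqueous work-up.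

Step 5
Reactants: 5 (R)-cryptone; 9 (2R)-2-(benzyloxy)propanal
Product: 11 (4R,6R)-6-[(1S,2R)-2-(benzyloxy)-1-hydroxypropyl]-4-(propan-2-yl)cyclohex-2-en-1-one, via lithium dienolate 10 (not isolated)
Conditions: LiN(iPr)2, THF, −78 °C; then 9, −78 °C
Reagents that add atoms: none
Why: Kinetic α′-deprotonation and lithium aldol addition through a closed chair transition state; axial attack on the half-chair dienolate trans to the pseudo-equatorial isopropyl group sets C5, and the anti, non-chelation mode fixes the temporary C4 carbinol.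

Step 6
Reactants: 11 aldol adduct
Product: 12 (4R,6R)-6-[(1S,2R)-2-(benzyloxy)-1-(tert-butyldimethylsilyloxy)propyl]-4-(propan-2-yl)cyclohex-2-en-1-one
Conditions: t-BuMe2SiOTf, 2,6-lutidine, CH2Cl2, −78 → 0 °C
Reagents that add atoms: tert-butyldimethylsilyl trifluoromethanesulfonate, CC(C)(C)[Si](C)(C)OS(=O)(=O)C(F)(F)F
Why: Silyl triflate silylation with a hindered base at low temperature masks the β-hydroxyl without retro-aldol or elimination.

Step 7
Reactants: 13 benzyl chloromethyl ether; 14 tributylstannane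
Product: 16 [(benzyloxy)methyl]tributylstannane, via tributylstannyllithium 15 (not isolated)
Conditions: LiN(iPr)2, THF, 0 °C; then 13, −78 → 23 °C
Reagents that add atoms: none
Why: Deprotonation of the tin hydride gives the stannyl anion, which displaces chloride from the α-chloro ether in an SN2 alkylation.

Step 8
Reactants: 12 silyl ether; 16 [(benzyloxy)methyl]tributylstannane
Product: 18 (1R,4R,6R)-1-[(benzyloxy)methyl]-6-[(1S,2R)-2-(benzyloxy)-1-(tert-butyldimethylsilyloxy)propyl]-4-(propan-2-yl)cyclohex-2-en-1-ol, via benzyloxymethyllithium 17 (not isolated)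
Conditions: n-BuLi, THF, −78 °C; then 12, −78 °C
Reagents that add atoms: none
Why: Tin–lithium exchange gives the α-alkoxy organolithium, which adds 1,2 to the enone carbonyl (C10) anti to the C5 substituent; this carbinol centre is erased in step 9.

Step 9
Reactants: 18 tertiary allylic alcohol
Product: 19 (4S,6R)-3-[(benzyloxy)methyl]-4-[(1S,2R)-2-(benzyloxy)-1-(tert-butyldimethylsilyloxy)propyl]-6-(propan-2-yl)cyclohex-2-en-1-one
Conditions: C5H5NH[CrO3Cl] (pyridinium chlorochromate), 4 Å MS, CH2Cl2, 23 °C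
Reagents that add atoms: pyridinium chlorochromate, [O-][Cr](=O)(=O)Cl.c1cc[nH+]cc1
Why: Oxidative 1,3-transposition of a tertiary allylic alcohol; the chromate ester undergoes a [3,3]-shift to C8 and is oxidised, giving the C8 enone with the C1 carbon on its β-position (C10).

Step 10
Reactants: 19 enone
Product: 21 (3R,4S,5S,7R,10R)-1,3-bis(benzyloxy)-4-(tert-butyldimethylsilyloxy)-15-nor-1,2-seco-eudesman-8-one, via silyl enol ether 20 (not isolated)
Conditions: Me2CuLi, Me3SiCl, THF, −78 → −20 °C; then 1 M HCl, 0 °C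
Reagents that add atoms: lithium dimethylcuprate, [Li+].C[Cu-]C
Why: Silyl-chloride-accelerated cuprate conjugate addition; the C5 arm lies pseudo-axial to avoid A(1,2) strain with the C10 substituent, so methyl attacks C10 axially from the opposite face and sets the quaternary centre with C1 cis to the arm.

Step 11
Reactants: 21 ketone
Product: 22 (3R,4S,5S,7R,10R)-1,3-bis(benzyloxy)-4-(tert-butyldimethylsilyloxy)-8,8-(ethylenedioxy)-15-nor-1,2-seco-eudesmane
Conditions: Me3SiOCH2CH2OSiMe3, Me3SiOTf (cat.), CH2Cl2, −78 → −20 °C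
Reagents that add atoms: 1,2-bis(trimethylsilyloxy)ethane, C[Si](C)(C)OCCO[Si](C)(C)C
Why: Silyl-triflate-catalysed ketalisation under aprotic, low-temperature conditions forms the dioxolane without enolising C8, so C7 keeps its configuration and the silyl and benzyl ethers survive.

Step 12
Reactants: 22 ketal silyl ether
Product: 23 (3R,4S,5S,7R,10R)-1,3-bis(benzyloxy)-8,8-(ethylenedioxy)-15-nor-1,2-seco-eudesman-4-ol
Conditions: Bu4NF, THF, 23 → 40 °C
Reagents that add atoms: none
Why: Fluoride-mediated desilylation is selective for the silyl ether; the ketal and the benzyl ethers are inert.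

Step 13
Reactants: 23 C4 alcohol
Product: 24 (3R,5S,7R,10R)-1,3-bis(benzyloxy)-8,8-(ethylenedioxy)-15-nor-1,2-seco-eudesman-4-one
Conditions: Dess–Martin periodinane, CH2Cl2, 0 → 23 °C
Reagents that add atoms: none
Why: Dess–Martin oxidation under non-basic conditions gives the α-benzyloxy ketone without epimerising C5 or C3.

Step 14
Reactants: 24 α-benzyloxy ketone
Product: 26 (3R,4S,5S,7R,10R)-4-acetoxy-1,3-bis(benzyloxy)-8,8-(ethylenedioxy)-1,2-seco-eudesmane, via bromomagnesium alkoxide 25 (not isolated)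
Conditions: MeMgBr, THF, −78 °C; then Ac2O, −78 → 23 °C
Reagents that add atoms: methylmagnesium bromide, C[Mg]Br; acetic anhydride, CC(=O)OC(C)=O
Why: Chelation-controlled Grignard addition followed by O-acylation of the alkoxide; magnesium bridges the C4 carbonyl and the C3 benzyloxy oxygen, methyl enters from the face of the C3 hydrogen (also the face remote from C10) to set C4 as S, and acetic anhydride traps the alkoxide as the tertiary acetate of the target.

Step 15
Reactants: 26 tertiary acetate
Product: 27 (3R,4S,5S,7R,10R)-4-acetoxy-8,8-(ethylenedioxy)-1,2-seco-eudesmane-1,3-diol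
Conditions: H2 (1 atm), Pd(OH)2/C, EtOAc, 23 °C
Reagents that add atoms: none
Why: Hydrogenolysis cleaves both benzyl ethers under neutral conditions that leave the tertiary acetate and the dioxolane untouched; the diol should be oxidised without delay to forestall acetyl migration.

Step 16
Reactants: 27 diol
Product: 29 (4S,5S,7R,10R)-4-acetoxy-8,8-(ethylenedioxy)-3-oxo-1,2-seco-eudesman-1-al, via bis-alkoxysulfonium salt 28 (not isolated)
Conditions: (COCl)2, DMSO, CH2Cl2, −78 °C; then Et3N, −78 → 0 °C
Reagents that add atoms: none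
Why: Swern oxidation; both hydroxyls are activated as alkoxysulfonium ions at −78 °C before base is added, so no lactol between C1 and O3 (and hence no lactone) can form, and the non-enolisable aldehyde and the methyl ketone are released together.

Step 17
Reactants: 29 ring B keto aldehyde
Product: 31 (4S,5S,7R,10S)-4-acetoxy-8,8-(ethylenedioxy)eudesm-1-en-3-one, via β-hydroxy ketone 30 (not isolated)
Conditions: Bn2NH2·O2CCF3 (dibenzylammonium trifluoroacetate, 0.5 equiv), 4 Å MS, toluene, 60 °C
Reagents that add atoms: none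
Why: The ammonium carboxylate promotes enolisation of the C3 methyl ketone towards C2 (and may activate the C1 aldehyde as its iminium ion); the C2 enol adds to C1 and the β-hydroxy ketone 30 loses water by E1cB elimination to give the C1=C2 enone. The closest known reaction type is the amine-salt-mediated intramolecular aldol condensation of keto aldehydes to cyclohexenones. Ring A closes in the 6-(enolexo)-exo-trig mode. No stereocentre is created, since C1 and C2 end up sp2 and the cis ring fusion is fixed by the C5 and C10 configurations set in steps 5 and 10. The only selectivity at stake is which carbon enolises and which carbonyl accepts: with C4 and C10 fully substituted, the ketone can enolise solely at C2 and the aldehyde not at all, and the ring B carbonyl is masked as its dioxolane. The buffered, weakly nucleophilic medium should leave the tertiary acetate and the dioxolane intact.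

Step 18
Reactants: 31 enone
Product: 32 (4S,5S,7R,10R)-4-acetoxy-8,8-(ethylenedioxy)eudesman-3-one
Conditions: H2 (1 atm), Pd/C, EtOAc, 23 °C
Reagents that add atoms: none
Why: Heterogeneous hydrogenation saturates the disubstituted C1=C2 bond; no stereocentre is created and ketone, acetate and ketal are not reduced.

Step 19
Reactants: 32 ketone
Product: 33 (3R,4S,5S,7R,10R)-4-acetoxy-8,8-(ethylenedioxy)eudesman-3-ol (3α-alcohol)
Conditions: NaBH4, CeCl3·7H2O, MeOH, −78 → −40 °C
Reagents that add atoms: none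
Why: Luche-type borohydride reduction; in the favoured ring A chair (C4 acetoxy axial, C4 methyl equatorial, the other chair having a 1,3-diaxial clash of the C4 and C10 methyls) the small hydride attacks C3 axially from the β face, anti to the axial C4–O bond, to give the equatorial 3α-alcohol, and low temperature limits acetyl migration.

Step 20
Reactants: 34 angelic acid
Product: 35 (2Z)-2-methylbut-2-en-1-ol
Conditions: LiAlH4, Et2O, 0 → 23 °C
Reagents that add atoms: none
Why: Hydride reduction of the carboxylic acid to the allylic alcohol should leave the Z double bond untouched.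

Step 21
Reactants: 35 (2Z)-2-methylbut-2-en-1-ol
Product: 36 [(2R,3S)-2,3-dimethyloxiran-2-yl]methanol
Conditions: Ti(OiPr)4, D-(−)-diethyl tartrate, t-BuOOH, 4 Å MS, CH2Cl2, −20 °C
Reagents that add atoms: tert-butyl hydroperoxide, CC(C)(C)OO
Why: Sharpless asymmetric epoxidation; the D-(−)-tartrate complex delivers oxygen to the face of the Z-allylic alcohol that gives the (2R,3S)-epoxy alcohol, with retention of alkene geometry.

Step 22
Reactants: 36 epoxy alcohol
Product: 37 (2S,3S)-2,3-dimethyloxirane-2-carboxylic acid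
Conditions: RuCl3·3H2O (cat.), NaIO4, MeCN/EtOAc/H2O, 23 °C
Reagents that add atoms: sodium periodate, [Na+].[O-]I(=O)(=O)=O; water, O
Why: RuO4-type oxidation of the primary alcohol to the acid through the aldehyde hydrate leaves the epoxide intact; the C2 descriptor changes to S only because the priorities change.

Step 23
Reactants: 33 3α-alcohol; 37 epoxy acid
Product: 39 (3R,4S,5S,7R,10R)-4-acetoxy-8,8-(ethylenedioxy)eudesman-3-yl (2S,3S)-2,3-dimethyloxirane-2-carboxylate, via mixed anhydride 38 (not isolated)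
Conditions: 2,4,6-trichlorobenzoyl chloride, Et3N, THF, 23 °C; then 33, DMAP, toluene, 23 → 40 °C
Reagents that add atoms: none
Why: Yamaguchi esterification; DMAP transfers the epoxy acyl group from the mixed anhydride to the equatorial 3α-hydroxyl with retention at every centre, the aroyl carbonyl being too hindered to compete.

Step 24
Reactants: 39 ester ketal
Product: 40 (3R,4S,5S,7R,10R)-4-acetoxy-8-oxoeudesman-3-yl (2S,3S)-2,3-dimethyloxirane-2-carboxylate (CNP0221066.1)
Conditions: PPTS, acetone/H2O, 50 °C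
Reagents that add atoms: water, O
Why: Mild acid-catalysed ketal hydrolysis, helped by relief of the 1,3-diaxial contact between a ketal oxygen and the C10 methyl, should spare the glycidic ester and the acetate; C7 keeps the equatorial isopropyl configuration that is also the thermodynamically favoured one.

Compound list
1 | 3-methylbutanal | CC(C)CC=O | starting material
2 | but-3-en-2-one | CC(=O)C=C | starting material
3 | (2R)-5-oxo-2-(propan-2-yl)hexanal | CC(=O)CC[C@@H](C=O)C(C)C | intermediate
4 | (4R)-3-hydroxy-4-(propan-2-yl)cyclohexan-1-one (C3 epimers, not isolated) | O=C1CC(O)[C@@H](C(C)C)CC1 | intermediate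
5 | (4R)-4-(propan-2-yl)cyclohex-2-en-1-one, (R)-cryptone | CC(C)[C@H]1CCC(=O)C=C1 | intermediate
6 | methyl (2R)-2-hydroxypropanoate | C[C@@H](O)C(=O)OC | starting material
7 | methyl (2R)-2-(benzyloxy)propanoate | C[C@@H](OCc1ccccc1)C(=O)OC | intermediate
8 | diisobutylaluminium hemiacetal of 7 (not isolated) | C[C@@H](OCc1ccccc1)C(OC)O[Al](CC(C)C)CC(C)C | intermediate
9 | (2R)-2-(benzyloxy)propanal | C[C@@H](OCc1ccccc1)C=O | intermediate
10 | lithium (4R)-4-(propan-2-yl)cyclohexa-1,5-dien-1-olate (not isolated) | [Li]OC1=CC[C@H](C(C)C)C=C1 | intermediate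
11 | (4R,6R)-6-[(1S,2R)-2-(benzyloxy)-1-hydroxypropyl]-4-(propan-2-yl)cyclohex-2-en-1-one | O=C1C=C[C@@H](C(C)C)C[C@@H]1[C@H](O)[C@@H](C)OCc2ccccc2 | intermediate
12 | (4R,6R)-6-[(1S,2R)-2-(benzyloxy)-1-(tert-butyldimethylsilyloxy)propyl]-4-(propan-2-yl)cyclohex-2-en-1-one | O=C1C=C[C@@H](C(C)C)C[C@@H]1[C@H](O[Si](C)(C)C(C)(C)C)[C@@H](C)OCc2ccccc2 | intermediate
13 | benzyl chloromethyl ether | ClCOCc1ccccc1 | starting material
14 | tributylstannane | CCCC[SnH](CCCC)CCCC | starting material
15 | tributylstannyllithium (not isolated) | [Li][Sn](CCCC)(CCCC)CCCC | intermediate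
16 | [(benzyloxy)methyl]tributylstannane | CCCC[Sn](CCCC)(CCCC)COCc1ccccc1 | intermediate
17 | [(benzyloxy)methyl]lithium (not isolated) | [Li]COCc1ccccc1 | intermediate
18 | (1R,4R,6R)-1-[(benzyloxy)methyl]-6-[(1S,2R)-2-(benzyloxy)-1-(tert-butyldimethylsilyloxy)propyl]-4-(propan-2-yl)cyclohex-2-en-1-ol | O[C@]1(COCc3ccccc3)C=C[C@@H](C(C)C)C[C@@H]1[C@H](O[Si](C)(C)C(C)(C)C)[C@@H](C)OCc2ccccc2 | intermediate
19 | (4S,6R)-3-[(benzyloxy)methyl]-4-[(1S,2R)-2-(benzyloxy)-1-(tert-butyldimethylsilyloxy)propyl]-6-(propan-2-yl)cyclohex-2-en-1-one | O=C1C=C(COCc3ccccc3)[C@@H]([C@H](O[Si](C)(C)C(C)(C)C)[C@@H](C)OCc2ccccc2)C[C@@H]1C(C)C | intermediate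
20 | C8 trimethylsilyl enol ether (C8=C9) of 21 (not isolated) | c3ccccc3COC[C@]1(C)C=C(O[Si](C)(C)C)[C@@H](C(C)C)C[C@@H]1[C@H](O[Si](C)(C)C(C)(C)C)[C@@H](C)OCc2ccccc2 | intermediate
21 | (3R,4S,5S,7R,10R)-1,3-bis(benzyloxy)-4-(tert-butyldimethylsilyloxy)-15-nor-1,2-seco-eudesman-8-one | c3ccccc3COC[C@]1(C)CC(=O)[C@@H](C(C)C)C[C@@H]1[C@H](O[Si](C)(C)C(C)(C)C)[C@@H](C)OCc2ccccc2 | intermediate
22 | (3R,4S,5S,7R,10R)-1,3-bis(benzyloxy)-4-(tert-butyldimethylsilyloxy)-8,8-(ethylenedioxy)-15-nor-1,2-seco-eudesmane | c3ccccc3COC[C@]1(C)CC4(OCCO4)[C@@H](C(C)C)C[C@@H]1[C@H](O[Si](C)(C)C(C)(C)C)[C@@H](C)OCc2ccccc2 | intermediate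
23 | (3R,4S,5S,7R,10R)-1,3-bis(benzyloxy)-8,8-(ethylenedioxy)-15-nor-1,2-seco-eudesman-4-ol | c3ccccc3COC[C@]1(C)CC4(OCCO4)[C@@H](C(C)C)C[C@@H]1[C@H](O)[C@@H](C)OCc2ccccc2 | intermediate
24 | (3R,5S,7R,10R)-1,3-bis(benzyloxy)-8,8-(ethylenedioxy)-15-nor-1,2-seco-eudesman-4-one | c3ccccc3COC[C@]1(C)CC4(OCCO4)[C@@H](C(C)C)C[C@@H]1C(=O)[C@@H](C)OCc2ccccc2 | intermediate
25 | bromomagnesium (4S)-alkoxide of the methyl adduct of 24 (not isolated) | c3ccccc3COC[C@]1(C)CC4(OCCO4)[C@@H](C(C)C)C[C@@H]1[C@](C)(O[Mg]Br)[C@@H](C)OCc2ccccc2 | intermediate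
26 | (3R,4S,5S,7R,10R)-4-acetoxy-1,3-bis(benzyloxy)-8,8-(ethylenedioxy)-1,2-seco-eudesmane | c3ccccc3COC[C@]1(C)CC4(OCCO4)[C@@H](C(C)C)C[C@@H]1[C@](C)(OC(C)=O)[C@@H](C)OCc2ccccc2 | intermediate
27 | (3R,4S,5S,7R,10R)-4-acetoxy-8,8-(ethylenedioxy)-1,2-seco-eudesmane-1,3-diol | OC[C@]1(C)CC2(OCCO2)[C@@H](C(C)C)C[C@@H]1[C@](C)(OC(C)=O)[C@@H](C)O | intermediate
28 | 1,3-bis(dimethylsulfonio-oxy) derivative of 27, dichloride (not isolated) | C[S+](C)OC[C@]1(C)CC2(OCCO2)[C@@H](C(C)C)C[C@@H]1[C@](C)(OC(C)=O)[C@@H](C)O[S+](C)C.[Cl-].[Cl-] | intermediate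
29 | (4S,5S,7R,10R)-4-acetoxy-8,8-(ethylenedioxy)-3-oxo-1,2-seco-eudesman-1-al (ring B keto aldehyde) | O=C[C@]1(C)CC2(OCCO2)[C@@H](C(C)C)C[C@@H]1[C@](C)(OC(C)=O)C(C)=O | intermediate
30 | (4S,5S,7R,10R)-4-acetoxy-8,8-(ethylenedioxy)-1-hydroxyeudesman-3-one (C1 epimers, not isolated) | CC(=O)O[C@]1(C)C(=O)CC(O)[C@]2(C)CC3(OCCO3)[C@@H](C(C)C)C[C@@H]21 | intermediate
31 | (4S,5S,7R,10S)-4-acetoxy-8,8-(ethylenedioxy)eudesm-1-en-3-one (cis-fused enone) | CC(=O)O[C@]1(C)C(=O)C=C[C@]2(C)CC3(OCCO3)[C@@H](C(C)C)C[C@@H]21 | intermediate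
32 | (4S,5S,7R,10R)-4-acetoxy-8,8-(ethylenedioxy)eudesman-3-one | CC(=O)O[C@]1(C)C(=O)CC[C@]2(C)CC3(OCCO3)[C@@H](C(C)C)C[C@@H]21 | intermediate
33 | (3R,4S,5S,7R,10R)-4-acetoxy-8,8-(ethylenedioxy)eudesman-3-ol | CC(=O)O[C@]1(C)[C@H](O)CC[C@]2(C)CC3(OCCO3)[C@@H](C(C)C)C[C@@H]21 | intermediate
34 | angelic acid, (2Z)-2-methylbut-2-enoic acid | C/C=C(/C)C(=O)O | starting material
35 | (2Z)-2-methylbut-2-en-1-ol | C/C=C(/C)CO | intermediate
36 | [(2R,3S)-2,3-dimethyloxiran-2-yl]methanol | OC[C@@]1(C)O[C@H]1C | intermediate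
37 | (2S,3S)-2,3-dimethyloxirane-2-carboxylic acid | OC(=O)[C@@]1(C)O[C@H]1C | intermediate
38 | (2S,3S)-2,3-dimethyloxirane-2-carboxylic 2,4,6-trichlorobenzoic anhydride (not isolated) | O=C(OC(=O)c1c(Cl)cc(Cl)cc1Cl)[C@@]2(C)O[C@H]2C | intermediate
39 | (3R,4S,5S,7R,10R)-4-acetoxy-8,8-(ethylenedioxy)eudesman-3-yl (2S,3S)-2,3-dimethyloxirane-2-carboxylate | CC(=O)O[C@]1(C)[C@H](OC(=O)[C@@]4(C)O[C@H]4C)CC[C@]2(C)CC3(OCCO3)[C@@H](C(C)C)C[C@@H]21 | intermediate
40 | (3R,4S,5S,7R,10R)-4-acetoxy-8-oxoeudesman-3-yl (2S,3S)-2,3-dimethyloxirane-2-carboxylate | CC(=O)O[C@]1(C)[C@H](OC(=O)[C@@]2(C)O[C@H]2C)CC[C@]2(C)CC(=O)[C@@H](C(C)C)C[C@@H]21 | target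

Total step count: 24 steps. Longest linear sequence: 18 steps (steps 1, 2, 5, 6, 8–19, 23 and 24).

Steps most likely to fail

Step 14: the tertiary bromomagnesium alkoxide may be too hindered to be acetylated in the flask, or the Grignard reagent may enolise the C4 ketone instead of adding. Fallback: starting from 24, the chelation-controlled addition is run on its own and quenched with water to give the tertiary carbinol F1. The neutral alcohol is then acetylated in a separate DMAP-catalysed acyl transfer (Ac2O, DMAP, Et3N, 50 °C), that is by nucleophilic catalysis and not by alkoxide trapping, and the route is rejoined at 26.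

Step 23: acylation of the hindered 3α-hydroxyl by the α,α-disubstituted acid may be slower than base-induced migration of the acetyl group from O4 to O3 (the same migration can already begin in step 19). Fallback: starting from 33, methanolysis (K2CO3, MeOH) removes the acetate from whichever oxygen carries it and gives the 3α,4α-diol F2. Yamaguchi acylation with 37 is then selective for the secondary hydroxyl and gives the hydroxy ester F3. The tertiary alcohol is acetylated last (Ac2O, DMAP, Et3N, 60 °C), and the route is rejoined at 39.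

Step 17: the condensation may stall before dehydration, or the amine salt may slowly attack the tertiary acetate or open the dioxolane. Fallback: starting from 29, kinetic deprotonation of the methyl ketone with LiN(SiMe3)2 in THF at −78 °C brings about intramolecular aldol addition to the β-hydroxy ketone 30, which is isolated. It is converted into the mesylate F4 (MsCl, Et3N, 0 °C) and eliminated with DBU, and the route is rejoined at 31.

Further compounds
F1 | step 14 | (3R,4S,5S,7R,10R)-1,3-bis(benzyloxy)-8,8-(ethylenedioxy)-1,2-seco-eudesman-4-ol | c3ccccc3COC[C@]1(C)CC4(OCCO4)[C@@H](C(C)C)C[C@@H]1[C@](C)(O)[C@@H](C)OCc2ccccc2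
F2 | step 23 | (3R,4S,5S,7R,10R)-8,8-(ethylenedioxy)eudesmane-3,4-diol | O[C@]1(C)[C@H](O)CC[C@]2(C)CC3(OCCO3)[C@@H](C(C)C)C[C@@H]21
F3 | step 23 | (3R,4S,5S,7R,10R)-8,8-(ethylenedioxy)-4-hydroxyeudesman-3-yl (2S,3S)-2,3-dimethyloxirane-2-carboxylate | O[C@]1(C)[C@H](OC(=O)[C@@]4(C)O[C@H]4C)CC[C@]2(C)CC3(OCCO3)[C@@H](C(C)C)C[C@@H]21
F4 | step 17 | (4S,5S,7R,10R)-4-acetoxy-8,8-(ethylenedioxy)-3-oxoeudesman-1-yl methanesulfonate (C1 epimers) | CC(=O)O[C@]1(C)C(=O)CC(OS(C)(=O)=O)[C@]2(C)CC3(OCCO3)[C@@H](C(C)C)C[C@@H]21
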